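Remark on the chemistry: positions carry halimane numbers throughout (ring A: C1–C5, C10; ring B: C5–C10; chain C11–C16 on C9; C17 on C8; C20 on C9). Compounds 3, 4, 6, 7 and 8 are carried as mixtures at C9, because the key step enolizes that centre.

## The problem

Target 25 is a halimane in which rings A and B share the tetrasubstituted C5=C10 double bond, so there is no ring-fusion stereocentre. Ring B carries four contiguous centres: C6 (S, free OH), C7 (R, acetate), C8 (S, methyl C17) and the quaternary C9 (R, methyl C20 and the C11–C16 chain). A fifth centre, the tertiary vinyl carbinol C13 (S), lies on a freely rotating chain. The hard part is the C8/C9 pair, a tertiary centre next to an all-carbon quaternary one with C17 cis to C11. Once it exists it can steer the cis-6,7-diol, because a reagent adding to a C6=C7 bond approaches from the face away from C17 and C11. It cannot reach C13, which therefore needs reagent control. Only C7 is acylated, so the two secondary hydroxyls must be told apart, and the acetate cannot be carried through organometallic or alkaline steps. The C13 tertiary allylic alcohol and the allylic C6–O bond ionize under acid, so the last protecting groups must come off without acid. The enabling feature is this: with C6–C7 as an alkene, ring B is a cyclohexa-1,3-diene (C10=C5–C6=C7) whose sp3 atoms are C8 and C9, and C9 bears C11, which can be a carboxyl carbon. That γ,δ-unsaturated acid (C11–C9–C8–C7=C6) is the product of an ester enolate Claisen rearrangement. Because the allylic oxygen on C6 and the enolate carbon C9 both hang on the C5=C10 bond, the ester is a six-membered lactone.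

## Retrosynthesis

**C7–O acyl bond (25 ⇒ 24 ⇒ 23).** The acetate is removed first because it would not survive the organolithium and alkaline peroxide used to build C13. In triol 24 the C7 hydroxyl is an open secondary alcohol, C6–OH is allylic and screened by the C4 methyl groups across C5, and C13–OH is tertiary, so kinetic acetylation should pick C7. Triol 24 comes from bis(triethylsilyl) ether 23. Silyl ethers are preferred to a ketal because fluoride removes them without acid. The forward steps must deliver regioselective monoacylation and nothing else.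

**C12–C13 bond (23 ⇒ 17 + 19, 19 ⇒ 18).** Cutting next to the carbinol carbon lets the stereocentre arrive with a small chiral reagent. Primary boronic ester 17 is joined to the lithiated carbamate 19 of (R)-but-3-en-2-ol 18, and the boron is then replaced by oxygen. The neighbouring cut, C13–C14 (vinyl addition to a methyl ketone), would give no control, since C13 is too far from the ring centres. The precursor 17 has no chain stereocentre at all. The forward reaction must be stereoretentive at boron capture and invertive in the 1,2-shift.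

**C12–B and C11=C12 (17 ⇒ 16 ⇒ 15).** The boronic ester is the anti-Markovnikov hydroboration product of vinyl compound 16, and 16 is the methylenation product of the neopentyl aldehyde 15. At this stage the only other alkene is the inert tetrasubstituted C5=C10 bond, so no selectivity question arises.

**C6–O and C7–O (15 ⇒ 14 ⇒ 13, then 13 ⇒ 12 ⇒ 11).** Both oxygens are removed together as a cis-dihydroxylation of the C6=C7 bond of diene aldehyde 13. This must precede any terminal vinyl group, which would compete. The face is set by the cis-disposed C17 and C11 groups. Aldehyde 13 is the acid 11 after reduction to alcohol 12 and re-oxidation. The precursor is two stereocentres poorer and contains only C8 and C9.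

**C8–C9 bond, ring B (11 ⇒ 8).** This is the key cut. Breaking C8–C9 in 11 and reconnecting C6 to the carboxyl oxygen gives lactone 8, in which ring B does not yet exist and the only controlled centre is C6. The competing cuts are weaker. A Diels–Alder disconnection of ring B would leave the ring alkene at C5=C6, not C5=C10. A C6–C7 cut would require the C8/C9 pair to be made acyclically beforehand. Here both centres arise in one stereospecific event from one carbinol centre. The forward [3,3] shift must outrun ring opening of the enolate and of its silyl ketene acetal, and it must pass through a boat.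

**C11–O and C6–H (8 ⇒ 7 ⇒ 6).** The lactone is opened to hydroxy ester 7, and the carbinol hydrogen is removed to give cross-conjugated dienone 6. The C6 centre then comes from a catalytic, reagent-controlled ketone reduction, in which the two alkenyl groups differ greatly in bulk. Lactonization must avoid both acid (7 is a doubly allylic alcohol) and strong base.

**C5–C6 and C6–C7 (6 ⇒ 4 + 5).** The ketone carbon is inserted between enol triflate 4 and (E)-prop-1-enylboronic acid 5 in a carbonylative coupling. The boronic acid brings the E geometry that later fixes C8. The alternative of adding a propenyl metal to an aldehyde would need two more steps to reach the same ketone.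

**C5–O and C9–C10 (4 ⇒ 3 ⇒ 1 + 2).** The triflate is the only possible enol derivative of keto ester 3, whose ketone has one α-hydrogen. Keto ester 3 is the alkylation product of 2,2-dimethylcyclohexanone 1 with methyl 2-bromopropanoate 2. Both starting materials are achiral or racemic commodity compounds, and the centres formed here are erased later.

## Roads not taken

**Alternative 1:** The cut is the biosynthetic one. Both rings are opened to geranylgeranyl diphosphate A1. Forward, a class 2 diterpene cyclase of the syn-copalyl type would protonate the terminal alkene, form C4–C5 and C9–C10, move hydride from C9 to C8 and methyl from C10 to C9, and lose the C5 proton to give syn-halima-5(10),13E-dien-15-yl diphosphate A2.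
- Merits: one step builds both rings, the C5=C10 alkene and the C8/C9 pair with enzyme control. In step count to the carbon skeleton it is clearly better than the chosen plan.
- Weak points: A2 has no oxygen at C6 or C7 and no C6=C7 alkene to receive it, so two C–H bonds must be oxidized on a ring where C1 is as allylic as C6. The chain arrives as a primary allylic diphosphate and still needs a stereocontrolled transposition to the C13 carbinol. The route also depends on an enzyme of exactly this product specificity.
- Comparison: the chosen plan sets against the shorter skeleton synthesis a C6=C7 alkene placed where the diol is needed and a reagent-controlled C13.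

**Alternative 2:** The cut is C1–C10, with ring B made first. Forward, halogen–lithium exchange of the iodide in vinylogous ester A3 triggers 1,2-addition to the C10 ketone, and acid transposes the product to enone A4 (Stork–Danheiser logic).
- Merits: the anionic closure is dependable, and in reliability of the key step this road is better than the chosen one. The C6 ketone is a handle for the C6 oxygen, and C13 is carried in from a defined building block.
- Weak points: A3 must already contain the C8/C9 pair with its full side chain, which needs its own asymmetric sequence. A fully substituted carbon (C4) has to be attached to C5 of a vinylogous ester. The addition must occur at a ketone flanked by the quaternary C9. The cis-6,7-diol then needs two separate operations (C7 hydroxylation, C6 reduction), each with its own facial question. The dioxolane must finally be turned into the vinyl group.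
- Comparison: the chosen plan sets against the safer ring closure a much shorter access to the C8/C9 pair and a one-step cis-diol.

**Alternative 3:** The cut is C6–C7. Forward, divalent samarium reduces dialdehyde A5 to a bridged diketyl that couples to the cis-diol A6.
- Merits: both oxygens and the C6–C7 bond arrive together without an oxidant, and C11 is already at the alcohol level. For the diol itself this is as good as or better than dihydroxylation.
- Weak points: A5 again needs the C8/C9 pair made acyclically. C8 is α to an aldehyde and can epimerize. The C6 aldehyde is an enal, whose ketyl is an allyl radical that can couple at C10 or be reduced. Two cis-diols (either face relative to C17) are possible.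
- Comparison: the chosen plan sets against the direct diol formation the creation of C8 and C9 in one stereospecific step, and a dihydroxylation whose face is dictated by those two centres.

Key step: step 6

## Steps

Step 1
Reactants: 1 2,2-dimethylcyclohexanone; 2 methyl 2-bromopropanoate (racemic)
Product: 3 methyl 2-(3,3-dimethyl-2-oxocyclohexyl)propanoate (racemic; both diastereomers)
Conditions: LiN(iPr)2, THF, −78 °C; then 2, DMPU, −78 → 0 °C
Reagents that add atoms: none
Why: Ketone enolate alkylation (SN2) forms C9–C10; the ketone has only one α-carbon with hydrogen, so the enolate is regiochemically fixed, and α-bromo esters are activated electrophiles. Both new centres are irrelevant: C10 becomes sp2 in step 2 and C9 is enolized in step 6.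

Step 2
Reactants: 3 methyl 2-(3,3-dimethyl-2-oxocyclohexyl)propanoate
Product: 4 methyl 2-{3,3-dimethyl-2-[(trifluoromethanesulfonyl)oxy]cyclohex-1-en-1-yl}propanoate (racemic)
Conditions: KN(SiMe3)2, THF, −78 °C; PhNTf2, −78 → 0 °C
Reagents that add atoms: N-phenylbis(trifluoromethanesulfonimide), O=S(=O)(N(c1ccccc1)S(=O)(=O)C(F)(F)F)C(F)(F)F
Why: Enol triflate formation by O-sulfonylation of the potassium enolate; the ketone α-proton is the most acidic C–H (several pK units below the ester α-proton), and the tetrasubstituted C5=C10 enol triflate is the only regioisomer the ketone can give. Such triflates are known from 2,2,6-trisubstituted cyclohexanones.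

Step 3
Reactants: 4 methyl 2-{3,3-dimethyl-2-[(trifluoromethanesulfonyl)oxy]cyclohex-1-en-1-yl}propanoate; 5 (E)-prop-1-enylboronic acid
Product: 6 methyl 2-{2-[(2E)-but-2-enoyl]-3,3-dimethylcyclohex-1-en-1-yl}propanoate (racemic)
Conditions: PdCl2(dppf) (5 mol%), K2CO3, CO (1 atm), anisole, 80 °C
Reagents that add atoms: carbon monoxide, [C-]#[O+]
Why: Carbonylative Suzuki–Miyaura coupling: zerovalent palladium inserts into the C5–OTf bond, CO insertion gives the acylpalladium (favoured at a hindered alkenyl centre), and transmetalation and reductive elimination form C5–C6 and C6–C7 with the E geometry of 5 retained. The enone is twisted out of conjugation by the C4 methyl groups, so the C9 proton stays too weakly acidic for carbonate to isomerize the product.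

Step 4
Reactants: 6 methyl 2-{2-[(2E)-but-2-enoyl]-3,3-dimethylcyclohex-1-en-1-yl}propanoate
Product: 7 methyl 2-{2-[(1S,2E)-1-hydroxybut-2-en-1-yl]-3,3-dimethylcyclohex-1-en-1-yl}propanoate (C6 S; mixture at C9)
Conditions: (R)-Me-CBS [(3aR)-1-methyl-3,3-diphenyltetrahydro-1H,3H-pyrrolo[1,2-c][1,3,2]oxazaborole] (20 mol%), BH3·SMe2, THF, −30 °C; MeOH
Reagents that add atoms: none
Why: Corey–Bakshi–Shibata reduction (1,2-reduction only): the ketone binds the ring boron through the lone pair on the side of the slim propenyl group, so the twisted 2,6,6-trisubstituted cyclohexenyl group acts as the large substituent and the (R)-catalyst should deliver hydride to give the (S)-carbinol at C6. The ester and the alkenes should be untouched at this temperature.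

Step 5
Reactants: 7 methyl 2-{2-[(1S,2E)-1-hydroxybut-2-en-1-yl]-3,3-dimethylcyclohex-1-en-1-yl}propanoate
Product: 8 (1S,4RS)-4,8,8-trimethyl-1-[(1E)-prop-1-en-1-yl]-1,4,5,6,7,8-hexahydro-3H-isochromen-3-one (C6 S; both C9 epimers)
Conditions: t-BuMgCl (1.05 equiv), THF, −40 → 0 °C; pH 7 buffer
Reagents that add atoms: none
Why: Lactonization by intramolecular transesterification: the chloromagnesium alkoxide and the ester are held cis on the C5=C10 bond and close the six-membered ring with loss of methoxide. The medium is neither acidic (the doubly allylic C6–O bond would ionize) nor strongly basic (the C9 proton would be removed), and C6 is untouched because only the O–H bond reacts.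

Step 6
Reactants: 8 (1S,4RS)-4,8,8-trimethyl-1-[(1E)-prop-1-en-1-yl]-1,4,5,6,7,8-hexahydro-3H-isochromen-3-one
Product: 11 (1R,2R)-1,2,5,5-tetramethyl-1,2,5,6,7,8-hexahydronaphthalene-1-carboxylic acid, via silyl ketene acetal 9 (not isolated), via trimethylsilyl ester 10 (not isolated)
Conditions: Me3SiCl/Et3N (1:1), THF, −100 °C; LiN(iPr)2 added slowly; −100 → 23 °C, then 50 °C; 1 M HCl
Reagents that add atoms: chlorotrimethylsilane, C[Si](C)(C)Cl (silyl group of 9 and 10; none of its atoms remains in 11)
Why: LiN(iPr)2 removes the C9 proton in the presence of Me3SiCl, so the enolate is O-silylated as it forms and gives the cyclic ketene acetal 9, in which C9=C11–O and C6–C7=C8 make up an allyl vinyl ether; a concerted suprafacial [3,3] shift forms C8–C9 while C6–O breaks, giving silyl ester 10, which acid hydrolyses to 11. The closest known reaction type is the Ireland–Claisen ring contraction of six-membered lactones bearing an alkenyl group on the carbinol carbon, which rearrange to cyclohexene-type carboxylic acids. Ring B is closed by the sigmatropic shift itself, as a six-membered carbocycle: C6 and C9 are tied by the two-atom C5=C10 bridge, so the termini C8 and C9 can only meet through a boat (bicyclo[2.2.2]-like) transition state. C9 is controlled by C6: the propenyl group can reach C9 only on the lactone face it occupies, so (S)-C6 is transferred to (R)-C9 while the original C9 configuration is erased by enolization. C8 is controlled by the E alkene geometry together with the forced boat, which places C17 cis to the C11 carboxyl. The selectivity needed is kinetic: the [3,3] shift must beat vinylogous β-elimination of the enolate and oxa-6π opening of the 2H-pyran 9, both of which would destroy C6. In its favour, silylation is in situ at −100 °C, the breaking C6–O bond is doubly allylic and the ketene acetal is donor-substituted, and either sense of ring opening would force a C6 substituent against the C4 methyl groups or into the C11 carboxyl. The temperature is capped at 50 °C so that the product diene does not undergo 1,5-hydrogen shifts.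

Step 7
Reactants: 11 (1R,2R)-1,2,5,5-tetramethyl-1,2,5,6,7,8-hexahydronaphthalene-1-carboxylic acid
Product: 12 [(1R,2R)-1,2,5,5-tetramethyl-1,2,5,6,7,8-hexahydronaphthalen-1-yl]methanol
Conditions: LiAlH4, THF, 0 °C → reflux
Reagents that add atoms: none
Why: Hydride reduction of a carboxylic acid to the primary alcohol; the unactivated diene is inert to LiAlH4 and no stereocentre is touched.

Step 8
Reactants: 12 [(1R,2R)-1,2,5,5-tetramethyl-1,2,5,6,7,8-hexahydronaphthalen-1-yl]methanol
Product: 13 (1R,2R)-1,2,5,5-tetramethyl-1,2,5,6,7,8-hexahydronaphthalene-1-carbaldehyde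
Conditions: Dess–Martin periodinane, NaHCO3, CH2Cl2, 0 → 23 °C
Reagents that add atoms: none
Why: Dess–Martin oxidation of a primary alcohol under buffered conditions; the aldehyde has no α-hydrogen, so it can neither epimerize nor move its double bonds.

Step 9
Reactants: 13 (1R,2R)-1,2,5,5-tetramethyl-1,2,5,6,7,8-hexahydronaphthalene-1-carbaldehyde
Product: 14 (1R,2S,3R,4S)-3,4-dihydroxy-1,2,5,5-tetramethyl-1,2,3,4,5,6,7,8-octahydronaphthalene-1-carbaldehyde
Conditions: OsO4 (3 mol%), NMO, acetone/H2O, 0 → 23 °C; Na2SO3
Reagents that add atoms: osmium tetroxide, O=[Os](=O)(=O)=O; N-methylmorpholine N-oxide, C[N+]1([O-])CCOCC1; water, O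
Why: Upjohn cis-dihydroxylation: OsO4 should add to the disubstituted C6=C7 bond, since the tetrasubstituted C5=C10 bond is shielded by the quaternary C4 and C9. Addition should come from the face opposite the allylic C8 methyl and the C9 formyl group, which are cis to each other, setting C6 (S) and C7 (R) with the diol cis to C20. The diol is trans to the formyl group and so cannot close to a hemiacetal.

Step 10
Reactants: 14 (1R,2S,3R,4S)-3,4-dihydroxy-1,2,5,5-tetramethyl-1,2,3,4,5,6,7,8-octahydronaphthalene-1-carbaldehyde
Product: 15 (1R,2S,3R,4S)-1,2,5,5-tetramethyl-3,4-bis[(triethylsilyl)oxy]-1,2,3,4,5,6,7,8-octahydronaphthalene-1-carbaldehyde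
Conditions: Et3SiOTf, 2,6-lutidine, CH2Cl2, −78 → 0 °C
Reagents that add atoms: triethylsilyl trifluoromethanesulfonate, CC[Si](CC)(CC)OS(=O)(=O)C(F)(F)F
Why: Silyl ether formation with a silyl triflate, reactive enough for the hindered C6 hydroxyl; the aldehyde cannot be enolized, so it does not form a silyl enol ether.

Step 11
Reactants: 15 (1R,2S,3R,4S)-1,2,5,5-tetramethyl-3,4-bis[(triethylsilyl)oxy]-1,2,3,4,5,6,7,8-octahydronaphthalene-1-carbaldehyde
Product: 16 (1R,2S,3R,4S)-1-ethenyl-1,2,5,5-tetramethyl-3,4-bis[(triethylsilyl)oxy]-1,2,3,4,5,6,7,8-octahydronaphthalene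
Conditions: Ph3PCH3Br, KOtBu, THF, 0 → 40 °C
Reagents that add atoms: methyltriphenylphosphonium bromide, C[P+](c1ccccc1)(c1ccccc1)c1ccccc1.[Br-]
Why: Wittig methylenation forms C11=C12; the unstabilized ylide is small enough for a neopentyl aldehyde, and there is no α-hydrogen or β-leaving group for the base to attack.

Step 12
Reactants: 16 (1R,2S,3R,4S)-1-ethenyl-1,2,5,5-tetramethyl-3,4-bis[(triethylsilyl)oxy]-1,2,3,4,5,6,7,8-octahydronaphthalene
Product: 17 2-{2-[(1R,2S,3R,4S)-1,2,5,5-tetramethyl-3,4-bis[(triethylsilyl)oxy]-1,2,3,4,5,6,7,8-octahydronaphthalen-1-yl]ethyl}-4,4,5,5-tetramethyl-1,3,2-dioxaborolane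
Conditions: HBpin, [Ir(cod)Cl]2 (2 mol%), dppe (4 mol%), CH2Cl2, 23 °C
Reagents that add atoms: pinacolborane, CC1(C)OBOC1(C)C
Why: Iridium-catalysed anti-Markovnikov hydroboration of a terminal alkene gives the primary pinacol boronic ester at C12; the tetrasubstituted C5=C10 bond does not react.

Step 13
Reactants: 18 (R)-but-3-en-2-ol
Product: 19 (2R)-but-3-en-2-yl N,N-di(propan-2-yl)carbamate
Conditions: NaH, THF, 0 °C; iPr2NCOCl, reflux
Reagents that add atoms: N,N-diisopropylcarbamoyl chloride, CC(C)N(C(C)C)C(Cl)=O
Why: O-Carbamoylation of the sodium alkoxide; the C–O bond at the stereocentre is not involved, so the configuration of 18 is kept.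

Step 14
Reactants: 17 2-{2-[(1R,2S,3R,4S)-1,2,5,5-tetramethyl-3,4-bis[(triethylsilyl)oxy]-1,2,3,4,5,6,7,8-octahydronaphthalen-1-yl]ethyl}-4,4,5,5-tetramethyl-1,3,2-dioxaborolane; 19 (2R)-but-3-en-2-yl N,N-di(propan-2-yl)carbamate
Product: 23 (3S)-3-methyl-5-{(1R,2S,3R,4S)-1,2,5,5-tetramethyl-3,4-bis[(triethylsilyl)oxy]-1,2,3,4,5,6,7,8-octahydronaphthalen-1-yl}pent-1-en-3-ol, via lithiated carbamate 20 (not isolated), via boronate complex 21 (not isolated), via tertiary boronic ester 22 (not isolated)
Conditions: 19, s-BuLi, TMEDA, Et2O, −78 °C; 17, −78 → 23 °C; then NaOH, H2O2, THF, 0 → 23 °C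
Reagents that add atoms: hydrogen peroxide, OO; sec-butyllithium, [Li]C(C)CC (lithium of 20 and 21 only)
Why: Lithiation–borylation–oxidation: deprotonation of 19 gives the configurationally stable α-lithio carbamate 20, which captures the boron of 17 with retention to give boronate complex 21; 1,2-migration of C12 from boron to carbon expels the carbamate with inversion to give tertiary allylic boronic ester 22, and alkaline peroxide replaces boron by oxygen with retention. These three stereospecific events should turn (R)-18 into (S)-C13 regardless of the distant ring centres. The reaction of lithiated secondary allylic carbamates with alkyl pinacol boronic esters is the known model.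

Step 15
Reactants: 23 (3S)-3-methyl-5-{(1R,2S,3R,4S)-1,2,5,5-tetramethyl-3,4-bis[(triethylsilyl)oxy]-1,2,3,4,5,6,7,8-octahydronaphthalen-1-yl}pent-1-en-3-ol
Product: 24 (1S,2R,3S,4R)-4-[(3S)-3-hydroxy-3-methylpent-4-en-1-yl]-3,4,8,8-tetramethyl-1,2,3,4,5,6,7,8-octahydronaphthalene-1,2-diol
Conditions: Bu4NF, THF, 0 → 23 °C
Reagents that add atoms: none
Why: Fluoride cleavage of both silyl ethers; no acid is present, so the tertiary allylic C13 alcohol and the allylic C6–O bond cannot ionize.

Step 16
Reactants: 24 (1S,2R,3S,4R)-4-[(3S)-3-hydroxy-3-methylpent-4-en-1-yl]-3,4,8,8-tetramethyl-1,2,3,4,5,6,7,8-octahydronaphthalene-1,2-diol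
Product: 25 (1S,2R,3S,4R)-1-hydroxy-4-[(3S)-3-hydroxy-3-methylpent-4-en-1-yl]-3,4,8,8-tetramethyl-1,2,3,4,5,6,7,8-octahydronaphthalen-2-yl acetate
Conditions: Ac2O (1.1 equiv), pyridine, CH2Cl2, −20 → 0 °C
Reagents that add atoms: acetic anhydride, CC(=O)OC(C)=O
Why: Kinetic monoacetylation: the C7 hydroxyl is an open secondary alcohol, the C6 hydroxyl is allylic and screened by the C4 methyl groups across C5, and the C13 hydroxyl is tertiary. The C7 acetate should therefore form first, as is usual for 6,7-dihydroxy terpenoids of this substitution pattern.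

## Compound list

1 | 2,2-dimethylcyclohexanone | CC1(C)CCCCC1=O | starting material
2 | methyl 2-bromopropanoate (racemic) | COC(=O)C(C)Br | starting material
3 | methyl 2-(3,3-dimethyl-2-oxocyclohexyl)propanoate | COC(=O)C(C)C1CCCC(C)(C)C1=O | intermediate
4 | methyl 2-{3,3-dimethyl-2-[(trifluoromethanesulfonyl)oxy]cyclohex-1-en-1-yl}propanoate | COC(=O)C(C)C1=C(OS(=O)(=O)C(F)(F)F)C(C)(C)CCC1 | intermediate
5 | (E)-prop-1-enylboronic acid | C/C=C/B(O)O | starting material
6 | methyl 2-{2-[(2E)-but-2-enoyl]-3,3-dimethylcyclohex-1-en-1-yl}propanoate | COC(=O)C(C)C1=C(C(=O)/C=C/C)C(C)(C)CCC1 | intermediate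
7 | methyl 2-{2-[(1S,2E)-1-hydroxybut-2-en-1-yl]-3,3-dimethylcyclohex-1-en-1-yl}propanoate | COC(=O)C(C)C1=C([C@@H](O)/C=C/C)C(C)(C)CCC1 | intermediate
8 | (1S,4RS)-4,8,8-trimethyl-1-[(1E)-prop-1-en-1-yl]-1,4,5,6,7,8-hexahydro-3H-isochromen-3-one | C/C=C/[C@@H]1OC(=O)C(C)C2=C1C(C)(C)CCC2 | intermediate
9 | (1S)-4,8,8-trimethyl-1-[(1E)-prop-1-en-1-yl]-3-[(trimethylsilyl)oxy]-5,6,7,8-tetrahydro-1H-isochromene | C/C=C/[C@@H]1OC(O[Si](C)(C)C)=C(C)C2=C1C(C)(C)CCC2 | intermediate (not isolated)
10 | trimethylsilyl (1R,2R)-1,2,5,5-tetramethyl-1,2,5,6,7,8-hexahydronaphthalene-1-carboxylate | C[Si](C)(C)OC(=O)[C@@]1(C)C2=C(C=C[C@H]1C)C(C)(C)CCC2 | intermediate (not isolated)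
11 | (1R,2R)-1,2,5,5-tetramethyl-1,2,5,6,7,8-hexahydronaphthalene-1-carboxylic acid | OC(=O)[C@@]1(C)C2=C(C=C[C@H]1C)C(C)(C)CCC2 | intermediate
12 | [(1R,2R)-1,2,5,5-tetramethyl-1,2,5,6,7,8-hexahydronaphthalen-1-yl]methanol | OC[C@@]1(C)C2=C(C=C[C@H]1C)C(C)(C)CCC2 | intermediate
13 | (1R,2R)-1,2,5,5-tetramethyl-1,2,5,6,7,8-hexahydronaphthalene-1-carbaldehyde | O=C[C@@]1(C)C2=C(C=C[C@H]1C)C(C)(C)CCC2 | intermediate
14 | (1R,2S,3R,4S)-3,4-dihydroxy-1,2,5,5-tetramethyl-1,2,3,4,5,6,7,8-octahydronaphthalene-1-carbaldehyde | O=C[C@@]1(C)C2=C([C@H](O)[C@H](O)[C@H]1C)C(C)(C)CCC2 | intermediate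
15 | (1R,2S,3R,4S)-1,2,5,5-tetramethyl-3,4-bis[(triethylsilyl)oxy]-1,2,3,4,5,6,7,8-octahydronaphthalene-1-carbaldehyde | O=C[C@@]1(C)C2=C([C@H](O[Si](CC)(CC)CC)[C@H](O[Si](CC)(CC)CC)[C@H]1C)C(C)(C)CCC2 | intermediate
16 | (1R,2S,3R,4S)-1-ethenyl-1,2,5,5-tetramethyl-3,4-bis[(triethylsilyl)oxy]-1,2,3,4,5,6,7,8-octahydronaphthalene | C=C[C@@]1(C)C2=C([C@H](O[Si](CC)(CC)CC)[C@H](O[Si](CC)(CC)CC)[C@H]1C)C(C)(C)CCC2 | intermediate
17 | 2-{2-[(1R,2S,3R,4S)-1,2,5,5-tetramethyl-3,4-bis[(triethylsilyl)oxy]-1,2,3,4,5,6,7,8-octahydronaphthalen-1-yl]ethyl}-4,4,5,5-tetramethyl-1,3,2-dioxaborolane | CC1(C)OB(CC[C@@]2(C)C3=C([C@H](O[Si](CC)(CC)CC)[C@H](O[Si](CC)(CC)CC)[C@H]2C)C(C)(C)CCC3)OC1(C)C | intermediate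
18 | (R)-but-3-en-2-ol | C=C[C@@H](C)O | starting material
19 | (2R)-but-3-en-2-yl N,N-di(propan-2-yl)carbamate | C=C[C@@H](C)OC(=O)N(C(C)C)C(C)C | intermediate
20 | (2R)-2-lithiobut-3-en-2-yl N,N-di(propan-2-yl)carbamate (TMEDA-solvated) | C=C[C@@]([Li])(C)OC(=O)N(C(C)C)C(C)C | intermediate (not isolated)
21 | lithium boronate complex of 17 and 20 (boron on the former carbanion carbon, configuration retained) | [Li+].C=C[C@@]([B-]1(CC[C@@]2(C)C3=C([C@H](O[Si](CC)(CC)CC)[C@H](O[Si](CC)(CC)CC)[C@H]2C)C(C)(C)CCC3)OC(C)(C)C(C)(C)O1)(C)OC(=O)N(C(C)C)C(C)C | intermediate (not isolated)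
22 | 2-[(3R)-3-methyl-5-{(1R,2S,3R,4S)-1,2,5,5-tetramethyl-3,4-bis[(triethylsilyl)oxy]-1,2,3,4,5,6,7,8-octahydronaphthalen-1-yl}pent-1-en-3-yl]-4,4,5,5-tetramethyl-1,3,2-dioxaborolane | C=C[C@@](C)(B1OC(C)(C)C(C)(C)O1)CC[C@@]2(C)C3=C([C@H](O[Si](CC)(CC)CC)[C@H](O[Si](CC)(CC)CC)[C@H]2C)C(C)(C)CCC3 | intermediate (not isolated)
23 | (3S)-3-methyl-5-{(1R,2S,3R,4S)-1,2,5,5-tetramethyl-3,4-bis[(triethylsilyl)oxy]-1,2,3,4,5,6,7,8-octahydronaphthalen-1-yl}pent-1-en-3-ol | C=C[C@@](C)(O)CC[C@@]1(C)C2=C([C@H](O[Si](CC)(CC)CC)[C@H](O[Si](CC)(CC)CC)[C@H]1C)C(C)(C)CCC2 | intermediate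
24 | (1S,2R,3S,4R)-4-[(3S)-3-hydroxy-3-methylpent-4-en-1-yl]-3,4,8,8-tetramethyl-1,2,3,4,5,6,7,8-octahydronaphthalene-1,2-diol | C=C[C@@](C)(O)CC[C@@]1(C)C2=C([C@H](O)[C@H](O)[C@H]1C)C(C)(C)CCC2 | intermediate
25 | (1S,2R,3S,4R)-1-hydroxy-4-[(3S)-3-hydroxy-3-methylpent-4-en-1-yl]-3,4,8,8-tetramethyl-1,2,3,4,5,6,7,8-octahydronaphthalen-2-yl acetate (halimane: 6S,7R,8S,9R,13S) | C=C[C@@](C)(O)CC[C@@]1(C)C2=C([C@H](O)[C@H](OC(C)=O)[C@H]1C)C(C)(C)CCC2 | target

## Step count and least certain steps

Total step count: 16. Longest linear sequence: 15 (steps 1–12 and 14–16; step 13 is a one-step branch).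

**Step 6 (key step).** The most likely failure is ring opening that competes with the [3,3] shift. The lithium dienolate can expel the C6 carboxylate oxygen by vinylogous β-elimination before it is silylated, and ketene acetal 9 can cleave the same C6–O bond by oxa-6π electrocyclic opening. Either path gives an achiral trienoic acid derivative and erases C6. If that triene recloses by 6π electrocyclization, it gives racemic material with C17 trans to C11.
- Fallback (sets out from 4, returns at 11): remove the lactone tether so that no leaving group is conjugated with the enolate.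
- Suzuki–Miyaura coupling of 4 with potassium vinyltrifluoroborate (PdCl2(dppf), Cs2CO3) would give methyl 2-(2-ethenyl-3,3-dimethylcyclohex-1-en-1-yl)propanoate F1.
- Saponification (LiOH) would give 2-(2-ethenyl-3,3-dimethylcyclohex-1-en-1-yl)propanoic acid F2.
- Carbodiimide esterification with (2S,3E)-pent-3-en-2-ol would give (2S,3E)-pent-3-en-2-yl 2-(2-ethenyl-3,3-dimethylcyclohex-1-en-1-yl)propanoate F3.
- An acyclic Ireland–Claisen rearrangement (KN(SiMe3)2, Me3SiCl; chair transition state with the carbinol methyl equatorial) would form C8–C9 and give (2R,3R,4E)-2-(2-ethenyl-3,3-dimethylcyclohex-1-en-1-yl)-2,3-dimethylhex-4-enoic acid F4.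
- Ring-closing metathesis of the dienyl vinyl group with the propenyl group (second-generation Grubbs catalyst, (H2IMes)(PCy3)Cl2Ru=CHPh) would close ring B with loss of propene and give 11.
- The price is that C9 then depends on the geometry of an acyclic, fully substituted ketene acetal (the cyclohexenyl group must sit cis to the silyloxy group), which the lactone fixes by its ring.

**Step 3.** The most likely failure is direct coupling without CO insertion, or sluggish transmetalation at the doubly flanked alkenylpalladium, which would leave triflate or give the diene.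
- Fallback (sets out from 4, returns at 6): form C5–C6 one oxidation level lower. A NiCl2-catalysed, CrCl2-mediated Nozaki–Hiyama–Kishi coupling of 4 with (E)-but-2-enal would give racemic methyl 2-{2-[(2E)-1-hydroxybut-2-en-1-yl]-3,3-dimethylcyclohex-1-en-1-yl}propanoate F5. Immediate MnO2 oxidation of this doubly allylic alcohol would give 6.

**Step 4.** The most likely failure is weak facial discrimination, because both ketone substituents are alkenyl groups and the selectivity rests on size alone. The C6 centre fixes the absolute configuration of the whole ring system.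
- Fallback (sets out from 6, returns at 7): reduce without control and resolve. Luche reduction (NaBH4, CeCl3·7H2O) would give the racemic dienol F5. A lipase with vinyl acetate is expected to acylate the (R)-alcohol to methyl 2-{2-[(1R,2E)-1-acetoxybut-2-en-1-yl]-3,3-dimethylcyclohex-1-en-1-yl}propanoate F6 and leave (S)-7. F6 can be recycled to 6 by methanolysis and MnO2 oxidation.

**Step 14.** The most likely failure is erosion of C13 purity: loss of configuration of the lithiated allyl carbamate, capture of boron at the γ-carbon, or a 1,3-boron shift in 22 before oxidation. If boron capture went with inversion rather than retention, (S)-but-3-en-2-ol would be used instead.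
- Fallback (sets out from 16, returns at 23): set C13 by asymmetric epoxidation.
- Hydroboration of 16 with 9-BBN would give the B-alkyl-9-borabicyclo[3.3.1]nonane F7.
- Suzuki–Miyaura B-alkyl coupling of F7 with (E)-3-iodobut-2-en-1-ol would give the (E)-allylic alcohol F8.
- Sharpless asymmetric epoxidation (Ti(OiPr)4, L-(+)-diethyl tartrate, t-BuOOH) would give the (2S,3S)-epoxy alcohol F9.
- Iodination (I2, PPh3, imidazole) would give the epoxy iodide F10.
- Zn would open F10 reductively to the tertiary vinyl carbinol 23 with C13 unchanged.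

**Step 16.** The most likely failure is non-selective acylation (C6 or both hydroxyls) or acetyl migration between O7 and O6.
- Fallback (sets out from 24, returns at 25): activate one oxygen. Bu2SnO would convert the cis-diol into the dibutylstannylene acetal F11, which AcCl at low temperature should acylate at the equatorial, less hindered O7.

## Further compounds

F1 | step 6 | methyl 2-(2-ethenyl-3,3-dimethylcyclohex-1-en-1-yl)propanoate (racemic) | COC(=O)C(C)C1=C(C=C)C(C)(C)CCC1
F2 | step 6 | 2-(2-ethenyl-3,3-dimethylcyclohex-1-en-1-yl)propanoic acid (racemic) | OC(=O)C(C)C1=C(C=C)C(C)(C)CCC1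
F3 | step 6 | (2S,3E)-pent-3-en-2-yl 2-(2-ethenyl-3,3-dimethylcyclohex-1-en-1-yl)propanoate (both α-epimers) | C/C=C/[C@H](C)OC(=O)C(C)C1=C(C=C)C(C)(C)CCC1
F4 | step 6 | (2R,3R,4E)-2-(2-ethenyl-3,3-dimethylcyclohex-1-en-1-yl)-2,3-dimethylhex-4-enoic acid | OC(=O)[C@](C)([C@H](C)/C=C/C)C1=C(C=C)C(C)(C)CCC1
F5 | step 3 | methyl 2-{2-[(2E)-1-hydroxybut-2-en-1-yl]-3,3-dimethylcyclohex-1-en-1-yl}propanoate (racemic at the carbinol) | COC(=O)C(C)C1=C(C(O)/C=C/C)C(C)(C)CCC1
F6 | step 4 | methyl 2-{2-[(1R,2E)-1-acetoxybut-2-en-1-yl]-3,3-dimethylcyclohex-1-en-1-yl}propanoate | COC(=O)C(C)C1=C([C@H](OC(C)=O)/C=C/C)C(C)(C)CCC1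
F7 | step 14 | 9-{2-[(1R,2S,3R,4S)-1,2,5,5-tetramethyl-3,4-bis[(triethylsilyl)oxy]-1,2,3,4,5,6,7,8-octahydronaphthalen-1-yl]ethyl}-9-borabicyclo[3.3.1]nonane | C1CCC2CCCC1B2CC[C@@]3(C)C4=C([C@H](O[Si](CC)(CC)CC)[C@H](O[Si](CC)(CC)CC)[C@H]3C)C(C)(C)CCC4
F8 | step 14 | (2E)-3-methyl-5-{(1R,2S,3R,4S)-1,2,5,5-tetramethyl-3,4-bis[(triethylsilyl)oxy]-1,2,3,4,5,6,7,8-octahydronaphthalen-1-yl}pent-2-en-1-ol | OC/C=C(\C)CC[C@@]1(C)C2=C([C@H](O[Si](CC)(CC)CC)[C@H](O[Si](CC)(CC)CC)[C@H]1C)C(C)(C)CCC2
F9 | step 14 | [(2S,3S)-3-methyl-3-{2-[(1R,2S,3R,4S)-1,2,5,5-tetramethyl-3,4-bis[(triethylsilyl)oxy]-1,2,3,4,5,6,7,8-octahydronaphthalen-1-yl]ethyl}oxiran-2-yl]methanol | OC[C@@H]1O[C@@]1(C)CC[C@@]2(C)C3=C([C@H](O[Si](CC)(CC)CC)[C@H](O[Si](CC)(CC)CC)[C@H]2C)C(C)(C)CCC3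
F10 | step 14 | (2R,3S)-2-(iodomethyl)-3-methyl-3-{2-[(1R,2S,3R,4S)-1,2,5,5-tetramethyl-3,4-bis[(triethylsilyl)oxy]-1,2,3,4,5,6,7,8-octahydronaphthalen-1-yl]ethyl}oxirane | IC[C@@H]1O[C@@]1(C)CC[C@@]2(C)C3=C([C@H](O[Si](CC)(CC)CC)[C@H](O[Si](CC)(CC)CC)[C@H]2C)C(C)(C)CCC3
F11 | step 16 | 6,7-O-dibutylstannylene acetal of triol 24 | C=C[C@@](C)(O)CC[C@@]1(C)C2=C([C@@H]3O[Sn](CCCC)(CCCC)O[C@@H]3[C@H]1C)C(C)(C)CCC2
A1 | alternative 1 | (2E,6E,10E)-geranylgeranyl diphosphate | CC(C)=CCC/C(C)=C/CC/C(C)=C/CC/C(C)=C/COP(=O)(O)OP(=O)(O)O
A2 | alternative 1 | syn-halima-5(10),13E-dien-15-yl diphosphate | OP(=O)(O)OP(=O)(O)OC/C=C(\C)CC[C@@]1(C)C2=C(CC[C@H]1C)C(C)(C)CCC2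
A3 | alternative 2 | 3-ethoxy-2-(5-iodo-2-methylpentan-2-yl)-5,6-dimethyl-6-[2-(2,2,4-trimethyl-1,3-dioxolan-4-yl)ethyl]cyclohex-2-en-1-one (C8, C9 and C13 as in the target) | CC1(C)OC[C@@](C)(O1)CC[C@@]2(C)C(=O)C(C(C)(C)CCCI)=C(OCC)C[C@H]2C
A4 | alternative 2 | bicyclic C6 enone with the C5=C10 bond and the dioxolane side chain | CC1(C)OC[C@@](C)(O1)CC[C@@]2(C)C3=C(C(=O)C[C@H]2C)C(C)(C)CCC3
A5 | alternative 3 | 2-(2-formyl-3,3-dimethylcyclohex-1-en-1-yl)-2,3-dimethyl-4-oxobutyl 2,2-dimethylpropanoate (C8 and C9 as in the target) | CC(C)(C)C(=O)OC[C@](C)([C@H](C)C=O)C1=C(C=O)C(C)(C)CCC1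
A6 | alternative 3 | bicyclic cis-6,7-diol with the C11 pivalate | CC(C)(C)C(=O)OC[C@@]1(C)C2=C([C@H](O)[C@H](O)[C@H]1C)C(C)(C)CCC2
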